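## Retrosynthetic overview

1. Final stage: the (Z)-enone comes from an ynone by semihydrogenation, the ynone from a propargylic alcohol, and the C5 isobutyryl group from bridgehead lithiation–acylation once C7 is quaternary.
2. Key disconnection: the C7–C1′ bond, made by an intermolecular aldol between the C7 enolate of a 7-silyloxybicyclo[3.2.1]octane-6,8-dione and 4-methyl-4-silyloxypent-2-ynal; exo attack sets the C7 carbinol.
3. Five-membered ring (formed second): the C5–C6 bond by intramolecular acylation of a cyclohexanone enolate with a pendant Weinreb amide; the C7 oxygen by enolate hydroxylation.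
4. Cyclohexanone: two α′-alkylations (prenyl, then the acetamide arm anti to the C4 prenyl) and a methyl cuprate addition on (S)-3-methyl-4-prenylcyclohex-2-enone.
5. Six-membered ring (formed first) and absolute configuration: organocatalytic Michael addition of 5-methylhex-4-enal to but-3-en-2-one, then aldol condensation.

Core locants: C1 = prenyl-bearing bridgehead, C2 = CH2, C3 = CH(prenyl), C4 = CMe2, C5 = acyl-bearing bridgehead, C6 = ring ketone, C7 = carbinol carbon, C8 = bridging ketone. Prenyl = 3-methylbut-2-en-1-yl; exo = the face of C6/C7 syn to C8.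

Assumption: metalated species that exist only until the next reagent or the quench of the same operation (enolates, the lithium acetylide, the bridgehead carbanion, alkoxide adducts) are treated as states of the reacting compound and are not numbered.

## Route

Step 1
Reactants: 1 2-methylbut-3-en-2-ol
Product: 2 ethyl 5-methylhex-4-enoate
Conditions: MeC(OEt)3, EtCO2H (cat.), 140 °C, EtOH distilled off
Reagents that add atoms: triethyl orthoacetate CC(OCC)(OCC)OCC
Why: Johnson–Claisen rearrangement of the tertiary allylic alcohol through its ketene acetal gives the γ,δ-unsaturated ester with the trisubstituted alkene in place, and no stereocenter is formed.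

Step 2
Reactants: 2 ethyl 5-methylhex-4-enoate
Product: 3 5-methylhex-4-enal
Conditions: i-Bu2AlH, CH2Cl2, −78 °C; then aq. potassium sodium tartrate
Reagents that add atoms: none
Why: Partial ester reduction with one equivalent of i-Bu2AlH at low temperature stops at the aluminium hemiacetal, which releases the aldehyde on work-up while the alkene is inert.

Step 3
Reactants: 3 5-methylhex-4-enal; 4 but-3-en-2-one
Product: 5 (2S)-2-prenyl-5-oxohexanal
Conditions: (S)-2-[methoxy(diphenyl)methyl]pyrrolidine (5 mol %), ethyl 3,4-dihydroxybenzoate (20 mol %), neat, 4 °C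
Reagents that add atoms: none
Why: In this enamine-catalysed intermolecular Michael addition the bulky diaryl carbinol ether of the (S)-catalyst shields one face of the E-enamine of 3, so the enone is attacked from the open face and the new α-stereocenter is set as S.

Step 4
Reactants: 5 (2S)-2-prenyl-5-oxohexanal
Product: 6 (4S)-4-prenylcyclohex-2-en-1-one
Conditions: LiOH (cat.), i-PrOH, rt
Reagents that add atoms: none
Why: Intramolecular aldol condensation, in which only the methyl ketone enolate can close a six-membered ring onto the aldehyde, gives the conjugated enone after dehydration and keeps the stereocenter, now γ to the carbonyl.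

Step 5
Reactants: 6 (4S)-4-prenylcyclohex-2-en-1-one
Product: 7 trimethyl{[(3S,4S)-3-methyl-4-prenylcyclohex-1-en-1-yl]oxy}silane
Conditions: Me2CuLi (from MeLi, CuI), Me3SiCl, THF, −78 °C
Reagents that add atoms: lithium dimethylcuprate [Li+].C[Cu-]C; chlorotrimethylsilane C[Si](C)(C)Cl
Why: Silyl-chloride-accelerated cuprate conjugate addition occurs anti to the C4 substituent (trans product) and traps the enolate regiospecifically as its silyl enol ether.

Step 6
Reactants: 7 trimethyl{[(3S,4S)-3-methyl-4-prenylcyclohex-1-en-1-yl]oxy}silane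
Product: 8 (4S)-3-methyl-4-prenylcyclohex-2-en-1-one
Conditions: Pd(OAc)2, MeCN, rt
Reagents that add atoms: none
Why: Saegusa–Ito oxidation proceeds through a palladium enolate that undergoes β-hydride elimination toward C3, which restores the enone and erases the temporary C3 stereocenter while C4 is untouched.

Step 7
Reactants: 8 (4S)-3-methyl-4-prenylcyclohex-2-en-1-one
Product: 9 (4R,6RS)-3-methyl-4,6-diprenylcyclohex-2-en-1-one (C6 epimers)
Conditions: LiN(i-Pr)2, THF, −78 °C; then prenyl bromide, −78 → 0 °C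
Reagents that add atoms: 1-bromo-3-methylbut-2-ene CC(C)=CCBr
Why: Kinetic deprotonation gives the cross-conjugated α′-enolate, which is C-alkylated by the allylic bromide in an SN2 enolate alkylation, and the C6 epimer mixture is irrelevant because C6 is re-enolized in the next step.

Step 8
Reactants: 9 (4R,6RS)-3-methyl-4,6-diprenylcyclohex-2-en-1-one
Product: 10 2-[(1S,5R)-4-methyl-1,5-diprenyl-2-oxocyclohex-3-en-1-yl]-N-methoxy-N-methylacetamide
Conditions: LiN(i-Pr)2, THF/DMPU, −78 °C; then BrCH2C(O)N(OMe)Me, −78 → −20 °C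
Reagents that add atoms: 2-bromo-N-methoxy-N-methylacetamide BrCC(=O)N(C)OC
Why: In this second α′-enolate alkylation the enone C4 prenyl group sits pseudoaxial to avoid allylic strain with the C3 methyl and blocks one face, so the α-bromoamide enters anti to it and sets the quaternary carbon with the acetamide arm trans to that prenyl group.

Step 9
Reactants: 10 2-[(1S,5R)-4-methyl-1,5-diprenyl-2-oxocyclohex-3-en-1-yl]-N-methoxy-N-methylacetamide
Product: 12 2-[(1S,5R)-4,4-dimethyl-1,5-diprenyl-2-oxocyclohexyl]-N-methoxy-N-methylacetamide, via trimethylsilyl enol ether 11 (not isolated)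
Conditions: Me2CuLi (from MeLi, CuI), Me3SiCl, THF, −78 → −30 °C; then 1 M HCl, THF, 0 °C
Reagents that add atoms: lithium dimethylcuprate [Li+].C[Cu-]C
Why: Silyl-chloride-accelerated cuprate 1,4-addition to the β-methyl enone builds the gem-dimethyl carbon (no new stereocenter) without touching the Weinreb amide, and mild acid hydrolysis of the silyl enol ether returns the ketone.

Step 10
Reactants: 12 2-[(1S,5R)-4,4-dimethyl-1,5-diprenyl-2-oxocyclohexyl]-N-methoxy-N-methylacetamide
Product: 13 (1S,3R,5R)-4,4-dimethyl-1,3-diprenylbicyclo[3.2.1]octane-6,8-dione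
Conditions: LiN(SiMe3)2, THF, −78 → 0 °C; then AcOH
Reagents that add atoms: none
Why: In this intramolecular Claisen-type acylation the only possible ketone enolate attacks the axial Weinreb amide arm to give a chelated tetrahedral adduct that resists retro-Claisen cleavage and collapses to the 1,3-diketone on quench, and the bridging forces the new C5 center cis to the arm with the C3 prenyl group equatorial.

Step 11
Reactants: 13 (1S,3R,5R)-4,4-dimethyl-1,3-diprenylbicyclo[3.2.1]octane-6,8-dione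
Product: 14 (1S,3R,5S,7S)-7-hydroxy-4,4-dimethyl-1,3-diprenylbicyclo[3.2.1]octane-6,8-dione
Conditions: KN(SiMe3)2, THF, −78 °C; then 2-(phenylsulfonyl)-3-phenyloxaziridine; then AcOH
Reagents that add atoms: 2-(phenylsulfonyl)-3-phenyloxaziridine O=S(=O)(c1ccccc1)N1OC1c1ccccc1
Why: Davis enolate hydroxylation can occur only at C7 because C5 is a bridgehead and C1 is quaternary, and the oxidant approaches the exo face to give the exo alcohol, a center that is re-enolized later.

Step 12
Reactants: 14 (1S,3R,5S,7S)-7-hydroxy-4,4-dimethyl-1,3-diprenylbicyclo[3.2.1]octane-6,8-dione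
Product: 15 (1S,3R,5S,7S)-4,4-dimethyl-1,3-diprenyl-7-[(triethylsilyl)oxy]bicyclo[3.2.1]octane-6,8-dione
Conditions: Et3SiOTf, 2,6-lutidine, CH2Cl2, −78 → 0 °C
Reagents that add atoms: triethylsilyl trifluoromethanesulfonate CC[Si](CC)(CC)OS(=O)(=O)C(F)(F)F
Why: O-silylation of the hindered secondary alcohol with a silyl triflate and a non-nucleophilic base gives the triethylsilyl ether without epimerization or enol silane formation.

Step 13
Reactants: 16 2-methylbut-3-yn-2-ol
Product: 17 triethyl[(2-methylbut-3-yn-2-yl)oxy]silane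
Conditions: Et3SiOTf, 2,6-lutidine, CH2Cl2, 0 °C
Reagents that add atoms: triethylsilyl trifluoromethanesulfonate CC[Si](CC)(CC)OS(=O)(=O)C(F)(F)F
Why: O-silylation with the silyl triflate protects the tertiary propargylic alcohol cleanly and leaves the terminal alkyne free for metalation.

Step 14
Reactants: 17 triethyl[(2-methylbut-3-yn-2-yl)oxy]silane
Product: 18 4-methyl-4-[(triethylsilyl)oxy]pent-2-ynal
Conditions: n-BuLi, THF, −78 °C; then DMF; then AcOH
Reagents that add atoms: N,N-dimethylformamide CN(C)C=O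
Why: Formylation of the lithium acetylide with the formamide gives a hemiaminal alkoxide that releases the ynal on acidic quench, which also keeps the liberated amine from adding to the ynal.

Step 15
Reactants: 15 (1S,3R,5S,7S)-4,4-dimethyl-1,3-diprenyl-7-[(triethylsilyl)oxy]bicyclo[3.2.1]octane-6,8-dione; 18 4-methyl-4-[(triethylsilyl)oxy]pent-2-ynal
Product: 19 (1S,3R,5S,7S)-7-{(1RS)-1-hydroxy-4-methyl-4-[(triethylsilyl)oxy]pent-2-yn-1-yl}-4,4-dimethyl-1,3-diprenyl-7-[(triethylsilyl)oxy]bicyclo[3.2.1]octane-6,8-dione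
Conditions: LiN(i-Pr)2, THF, −78 °C; then 18; then AcOH, −78 °C
Reagents that add atoms: none
Why: In this intermolecular aldol addition the lithium enolate of 15, which can form only toward C7, attacks the unhindered ynal from the exo face, so the new C–C bond is exo and the silyloxy group endo (7S), while the propargylic carbinol forms as an epimer mixture that is oxidized away later.

Step 16
Reactants: 19 aldol adduct (free propargylic alcohol)
Product: 20 (1S,3R,5S,7S)-4,4-dimethyl-1,3-diprenyl-7-[(triethylsilyl)oxy]-7-{(1RS)-4-methyl-4-[(triethylsilyl)oxy]-1-[(trimethylsilyl)oxy]pent-2-yn-1-yl}bicyclo[3.2.1]octane-6,8-dione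
Conditions: Me3SiCl, imidazole, CH2Cl2, 0 °C
Reagents that add atoms: chlorotrimethylsilane C[Si](C)(C)Cl
Why: O-silylation of the secondary propargylic alcohol as a labile trimethylsilyl ether blocks retro-aldol cleavage under the strongly basic conditions of the next step.

Step 17
Reactants: 20 trimethylsilyl-protected aldol adduct
Product: 21 (1S,3R,5R,7S)-4,4-dimethyl-1,3-diprenyl-5-(2-methylpropanoyl)-7-[(triethylsilyl)oxy]-7-{(1RS)-4-methyl-4-[(triethylsilyl)oxy]-1-[(trimethylsilyl)oxy]pent-2-yn-1-yl}bicyclo[3.2.1]octane-6,8-dione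
Conditions: lithium 2,2,6,6-tetramethylpiperidide (from the amine and n-BuLi), THF, −78 → −40 °C; then i-PrCOCl, −78 °C
Reagents that add atoms: 2-methylpropanoyl chloride CC(C)C(=O)Cl
Why: In this bridgehead metalation–acylation the C5–H is the only proton α to a carbonyl, so the hindered amide base gives a pyramidal carbanion stabilized inductively by both flanking ketones, and it is C-acylated with retention because the bicycle fixes the configuration.

Step 18
Reactants: 21 C5-acylated trimethylsilyl ether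
Product: 22 (1S,3R,5R,7S)-7-{(1RS)-1-hydroxy-4-methyl-4-[(triethylsilyl)oxy]pent-2-yn-1-yl}-4,4-dimethyl-1,3-diprenyl-5-(2-methylpropanoyl)-7-[(triethylsilyl)oxy]bicyclo[3.2.1]octane-6,8-dione
Conditions: PPTS (cat.), MeOH, 0 °C
Reagents that add atoms: none
Why: Acid-catalysed methanolysis removes the secondary trimethylsilyl ether far faster than the two hindered tertiary triethylsilyl ethers.

Step 19
Reactants: 22 propargylic alcohol
Product: 23 (1S,3R,5R,7S)-4,4-dimethyl-1,3-diprenyl-7-{4-methyl-4-[(triethylsilyl)oxy]pent-2-ynoyl}-5-(2-methylpropanoyl)-7-[(triethylsilyl)oxy]bicyclo[3.2.1]octane-6,8-dione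
Conditions: Dess–Martin periodinane, CH2Cl2, 0 °C → rt
Reagents that add atoms: none
Why: Dess–Martin oxidation of the propargylic alcohol under near-neutral conditions gives the ynone and removes the undefined carbinol center without affecting alkenes or silyl ethers.

Step 20
Reactants: 23 ynone
Product: 24 (1S,3R,5R,7S)-4,4-dimethyl-1,3-diprenyl-7-{(2Z)-4-methyl-4-[(triethylsilyl)oxy]pent-2-enoyl}-5-(2-methylpropanoyl)-7-[(triethylsilyl)oxy]bicyclo[3.2.1]octane-6,8-dione
Conditions: H2 (1 atm), Pd/CaCO3 poisoned with Pb(OAc)2, quinoline, EtOAc, rt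
Reagents that add atoms: none
Why: Lindlar-type semihydrogenation delivers both hydrogens to the same face of the alkyne on the poisoned palladium surface to give the (Z)-enone, while the trisubstituted prenyl alkenes are not reduced.

Step 21
Reactants: 24 (Z)-enone bis(triethylsilyl) ether
Product: 25 (1S,3R,5R,7S)-7-hydroxy-7-[(2Z)-4-hydroxy-4-methylpent-2-enoyl]-4,4-dimethyl-1,3-diprenyl-5-(2-methylpropanoyl)bicyclo[3.2.1]octane-6,8-dione (CNP0190794.1)
Conditions: HF·pyridine, pyridine, THF, 0 °C → rt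
Reagents that add atoms: none
Why: Buffered fluoride desilylation cleaves both triethylsilyl ethers without strong base, which avoids retro-Claisen cleavage of the bridgehead triketone and isomerization of the (Z)-enone.

## Compound list

1 | 2-methylbut-3-en-2-ol | CC(C)(O)C=C | starting material
2 | ethyl 5-methylhex-4-enoate | CCOC(=O)CCC=C(C)C | intermediate
3 | 5-methylhex-4-enal | CC(C)=CCCC=O | intermediate
4 | but-3-en-2-one | CC(=O)C=C | starting material
5 | (2S)-2-(3-methylbut-2-en-1-yl)-5-oxohexanal | O=C[C@H](CC=C(C)C)CCC(C)=O | intermediate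
6 | (4S)-4-(3-methylbut-2-en-1-yl)cyclohex-2-en-1-one | O=C1C=C[C@H](CC=C(C)C)CC1 | intermediate
7 | trimethyl{[(3S,4S)-3-methyl-4-(3-methylbut-2-en-1-yl)cyclohex-1-en-1-yl]oxy}silane | C[Si](C)(C)OC1=C[C@@H](C)[C@H](CC=C(C)C)CC1 | intermediate
8 | (4S)-3-methyl-4-(3-methylbut-2-en-1-yl)cyclohex-2-en-1-one | O=C1C=C(C)[C@H](CC=C(C)C)CC1 | intermediate
9 | (4R,6RS)-3-methyl-4,6-bis(3-methylbut-2-en-1-yl)cyclohex-2-en-1-one | O=C1C=C(C)[C@H](CC=C(C)C)CC1CC=C(C)C | intermediate
10 | 2-[(1S,5R)-4-methyl-1,5-bis(3-methylbut-2-en-1-yl)-2-oxocyclohex-3-en-1-yl]-N-methoxy-N-methylacetamide | CC(C)=CC[C@@H]1C[C@](CC(=O)N(C)OC)(CC=C(C)C)C(=O)C=C1C | intermediate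
11 | 2-{(1S,5R)-4,4-dimethyl-1,5-bis(3-methylbut-2-en-1-yl)-2-[(trimethylsilyl)oxy]cyclohex-2-en-1-yl}-N-methoxy-N-methylacetamide | CC(C)=CC[C@@H]1C[C@](CC(=O)N(C)OC)(CC=C(C)C)C(O[Si](C)(C)C)=CC1(C)C | intermediate
12 | 2-[(1S,5R)-4,4-dimethyl-1,5-bis(3-methylbut-2-en-1-yl)-2-oxocyclohexyl]-N-methoxy-N-methylacetamide | CC(C)=CC[C@@H]1C[C@](CC(=O)N(C)OC)(CC=C(C)C)C(=O)CC1(C)C | intermediate
13 | (1S,3R,5R)-4,4-dimethyl-1,3-bis(3-methylbut-2-en-1-yl)bicyclo[3.2.1]octane-6,8-dione | CC(C)=CC[C@@H]1C[C@]2(CC=C(C)C)C(=O)[C@@H](C(=O)C2)C1(C)C | intermediate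
14 | (1S,3R,5S,7S)-7-hydroxy-4,4-dimethyl-1,3-bis(3-methylbut-2-en-1-yl)bicyclo[3.2.1]octane-6,8-dione (7-OH exo) | CC(C)=CC[C@@H]1C[C@]2(CC=C(C)C)C(=O)[C@@H](C(=O)[C@H]2O)C1(C)C | intermediate
15 | (1S,3R,5S,7S)-4,4-dimethyl-1,3-bis(3-methylbut-2-en-1-yl)-7-[(triethylsilyl)oxy]bicyclo[3.2.1]octane-6,8-dione | CC(C)=CC[C@@H]1C[C@]2(CC=C(C)C)C(=O)[C@@H](C(=O)[C@H]2O[Si](CC)(CC)CC)C1(C)C | intermediate
16 | 2-methylbut-3-yn-2-ol | CC(C)(O)C#C | starting material
17 | triethyl[(2-methylbut-3-yn-2-yl)oxy]silane | CC[Si](CC)(CC)OC(C)(C)C#C | intermediate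
18 | 4-methyl-4-[(triethylsilyl)oxy]pent-2-ynal | CC[Si](CC)(CC)OC(C)(C)C#CC=O | intermediate
19 | (1S,3R,5S,7S)-7-{(1RS)-1-hydroxy-4-methyl-4-[(triethylsilyl)oxy]pent-2-yn-1-yl}-4,4-dimethyl-1,3-bis(3-methylbut-2-en-1-yl)-7-[(triethylsilyl)oxy]bicyclo[3.2.1]octane-6,8-dione | CC(C)=CC[C@@H]1C[C@]2(CC=C(C)C)C(=O)[C@@H](C(=O)[C@@]2(O[Si](CC)(CC)CC)C(O)C#CC(C)(C)O[Si](CC)(CC)CC)C1(C)C | intermediate
20 | (1S,3R,5S,7S)-4,4-dimethyl-1,3-bis(3-methylbut-2-en-1-yl)-7-[(triethylsilyl)oxy]-7-{(1RS)-4-methyl-4-[(triethylsilyl)oxy]-1-[(trimethylsilyl)oxy]pent-2-yn-1-yl}bicyclo[3.2.1]octane-6,8-dione | CC(C)=CC[C@@H]1C[C@]2(CC=C(C)C)C(=O)[C@@H](C(=O)[C@@]2(O[Si](CC)(CC)CC)C(O[Si](C)(C)C)C#CC(C)(C)O[Si](CC)(CC)CC)C1(C)C | intermediate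
21 | (1S,3R,5R,7S)-4,4-dimethyl-1,3-bis(3-methylbut-2-en-1-yl)-5-(2-methylpropanoyl)-7-[(triethylsilyl)oxy]-7-{(1RS)-4-methyl-4-[(triethylsilyl)oxy]-1-[(trimethylsilyl)oxy]pent-2-yn-1-yl}bicyclo[3.2.1]octane-6,8-dione | CC(C)=CC[C@@H]1C[C@]2(CC=C(C)C)C(=O)[C@@](C(=O)C(C)C)(C(=O)[C@@]2(O[Si](CC)(CC)CC)C(O[Si](C)(C)C)C#CC(C)(C)O[Si](CC)(CC)CC)C1(C)C | intermediate
22 | (1S,3R,5R,7S)-7-{(1RS)-1-hydroxy-4-methyl-4-[(triethylsilyl)oxy]pent-2-yn-1-yl}-4,4-dimethyl-1,3-bis(3-methylbut-2-en-1-yl)-5-(2-methylpropanoyl)-7-[(triethylsilyl)oxy]bicyclo[3.2.1]octane-6,8-dione | CC(C)=CC[C@@H]1C[C@]2(CC=C(C)C)C(=O)[C@@](C(=O)C(C)C)(C(=O)[C@@]2(O[Si](CC)(CC)CC)C(O)C#CC(C)(C)O[Si](CC)(CC)CC)C1(C)C | intermediate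
23 | (1S,3R,5R,7S)-4,4-dimethyl-1,3-bis(3-methylbut-2-en-1-yl)-7-{4-methyl-4-[(triethylsilyl)oxy]pent-2-ynoyl}-5-(2-methylpropanoyl)-7-[(triethylsilyl)oxy]bicyclo[3.2.1]octane-6,8-dione | CC(C)=CC[C@@H]1C[C@]2(CC=C(C)C)C(=O)[C@@](C(=O)C(C)C)(C(=O)[C@@]2(O[Si](CC)(CC)CC)C(=O)C#CC(C)(C)O[Si](CC)(CC)CC)C1(C)C | intermediate
24 | (1S,3R,5R,7S)-4,4-dimethyl-1,3-bis(3-methylbut-2-en-1-yl)-7-{(2Z)-4-methyl-4-[(triethylsilyl)oxy]pent-2-enoyl}-5-(2-methylpropanoyl)-7-[(triethylsilyl)oxy]bicyclo[3.2.1]octane-6,8-dione | CC(C)=CC[C@@H]1C[C@]2(CC=C(C)C)C(=O)[C@@](C(=O)C(C)C)(C(=O)[C@@]2(O[Si](CC)(CC)CC)C(=O)/C=C\C(C)(C)O[Si](CC)(CC)CC)C1(C)C | intermediate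
25 | (1S,3R,5R,7S)-7-hydroxy-7-[(2Z)-4-hydroxy-4-methylpent-2-enoyl]-4,4-dimethyl-1,3-bis(3-methylbut-2-en-1-yl)-5-(2-methylpropanoyl)bicyclo[3.2.1]octane-6,8-dione | CC(C)=CC[C@@H]1C[C@]2(CC=C(C)C)C(=O)[C@@](C(=O)C(C)C)(C(=O)[C@@]2(O)C(=O)/C=C\C(C)(C)O)C1(C)C | target

## Count and risks

Total steps: 21. Longest linear sequence: 19 (steps 1–12 and 15–21); the ynal 18 is made in two steps (13, 14).

Most likely to fail, first: step 17, the bridgehead acylation. A bridgehead carbanion in a bicyclo[3.2.1]octane cannot be enolate-stabilized, and the acid chloride is a hindered electrophile next to the gem-dimethyl carbon. The fallback sets out from 20 and keeps the metalation but traps the carbanion with 2-methylpropanal, a smaller and more reactive electrophile, to give the bridgehead carbinol F1. PPTS in methanol then removes the trimethylsilyl group to give the diol F2, and Dess–Martin periodinane oxidizes both secondary alcohols at once. This comes back to the route at 23.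

Second: step 15, the aldol. The only enolizable hydrogen of 15 is the endo C7–H, which is shielded by the six-membered ring. The lithium enolate may also suffer silyl migration between the two oxygens or retro-aldol loss of the adduct. The fallback sets out from 15 and avoids amide-base deprotonation: soft enolization with Me3SiOTf and Et3N gives the enediol bis-silyl ether F3. A fluoride-catalysed Mukaiyama-type aldol with 18 (n-Bu4N[Ph3SiF2] cat., THF, −78 → 0 °C) then unmasks the C6 enolate by attack on the less hindered trimethylsilyl group, bonds C7 to the aldehyde from the exo face and passes the silyl group to the new alkoxide. This comes back to the route at 20.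

Third: step 10, the ring closure. The neopentyl enolate may add sluggishly to the Weinreb amide, or the amide may be enolized instead. The fallback sets out from 10 and replaces the acylation by an aldol–oxidation sequence. The cuprate addition is repeated with non-aqueous work-up so that the silyl enol ether 11 is isolated. i-Bu2AlH at −78 °C reduces its Weinreb amide to the aldehyde F4. n-Bu4NF in THF (−78 → 0 °C) triggers an intramolecular aldol to the bicyclic ketol F5; no Lewis acid is used, so the neighbouring prenyl group cannot undergo a carbonyl-ene reaction. Dess–Martin oxidation then comes back to the route at 13.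

## Further compounds

F1 | step 17 | (1S,3R,5R,7S)-5-[(1RS)-1-hydroxy-2-methylpropyl]-4,4-dimethyl-1,3-bis(3-methylbut-2-en-1-yl)-7-[(triethylsilyl)oxy]-7-{(1RS)-4-methyl-4-[(triethylsilyl)oxy]-1-[(trimethylsilyl)oxy]pent-2-yn-1-yl}bicyclo[3.2.1]octane-6,8-dione | CC(C)=CC[C@@H]1C[C@]2(CC=C(C)C)C(=O)[C@@](C(O)C(C)C)(C(=O)[C@@]2(O[Si](CC)(CC)CC)C(O[Si](C)(C)C)C#CC(C)(C)O[Si](CC)(CC)CC)C1(C)C
F2 | step 17 | (1S,3R,5R,7S)-7-{(1RS)-1-hydroxy-4-methyl-4-[(triethylsilyl)oxy]pent-2-yn-1-yl}-5-[(1RS)-1-hydroxy-2-methylpropyl]-4,4-dimethyl-1,3-bis(3-methylbut-2-en-1-yl)-7-[(triethylsilyl)oxy]bicyclo[3.2.1]octane-6,8-dione | CC(C)=CC[C@@H]1C[C@]2(CC=C(C)C)C(=O)[C@@](C(O)C(C)C)(C(=O)[C@@]2(O[Si](CC)(CC)CC)C(O)C#CC(C)(C)O[Si](CC)(CC)CC)C1(C)C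
F3 | step 15 | (1S,3R,5R)-4,4-dimethyl-1,3-bis(3-methylbut-2-en-1-yl)-7-[(triethylsilyl)oxy]-6-[(trimethylsilyl)oxy]bicyclo[3.2.1]oct-6-en-8-one | CC(C)=CC[C@@H]1C[C@]2(CC=C(C)C)C(=O)[C@@H](C(O[Si](C)(C)C)=C2O[Si](CC)(CC)CC)C1(C)C
F4 | step 10 | 2-{(1S,5R)-4,4-dimethyl-1,5-bis(3-methylbut-2-en-1-yl)-2-[(trimethylsilyl)oxy]cyclohex-2-en-1-yl}acetaldehyde | CC(C)=CC[C@@H]1C[C@](CC=O)(CC=C(C)C)C(O[Si](C)(C)C)=CC1(C)C
F5 | step 10 | (1S,3R,5R,6RS)-6-hydroxy-4,4-dimethyl-1,3-bis(3-methylbut-2-en-1-yl)bicyclo[3.2.1]octan-8-one | CC(C)=CC[C@@H]1C[C@]2(CC=C(C)C)C(=O)[C@@H](C(O)C2)C1(C)C
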